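**Retrosynthetic overview**

1. Target ⇐ dienone–phenol ring expansion of a spiro[4.5]decadienone: C7' shifts 1,2 from C1 to C2 of ring A, turning the spiro cyclopentane into ring B of the tetralin.
2. Spirodienone ⇐ dearomative five-ring closure (C1–C7') of the syringyl phenolate onto a guaiacyl p-quinone methide generated from a 1,4-diaryl-2,3-dimethylbutan-1-ol.
3. Butanol (C7–aryl bond, C8 centre) ⇐ anti-selective hydroboration / B-alkyl Suzuki coupling of a homoallylic alcohol with 4-bromo-2,6-dimethoxyphenol (from resorcinol).
4. Homoallylic alcohol (C7'–C8' bond, C8' centre) ⇐ catalytic asymmetric tiglylation of vanillin (from catechol and glyoxylic acid).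
5. Ring order: both arenes come from bought diphenols; the spiro cyclopentane is closed first and is then expanded to the six-membered ring B.

Assumption: (E)-1-bromo-2-methylbut-2-ene (tiglyl bromide) is taken as commercially available. C7, C8, C7', C8' are the lignan numbers of the butane carbons; ring A is the trioxygenated arene, ring B the saturated ring.

**Route**

Step 1
Reactants: 1 catechol
Product: 2 guaiacol (2-methoxyphenol)
Conditions: MeI (1.0 equiv), K2CO3 (1.0 equiv), acetone, reflux; distil
Reagents that add atoms: iodomethane, CI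
Why: Williamson mono-O-methylation of one of two equivalent phenols; veratrole and unreacted catechol are removed by distillation.

Step 2
Reactants: 2 guaiacol; 3 glyoxylic acid
Product: 6 vanillin (4-hydroxy-3-methoxybenzaldehyde), via mandelic acid 4 (not isolated), via keto acid 5 (not isolated)
Conditions: NaOH, H2O, 30 °C; then CuSO4 (cat.), air, NaOH, 95 °C; then H2SO4 to pH 3, 60 °C
Reagents that add atoms: none
Why: Electrophilic substitution of the guaiacolate para to the phenoxide by glyoxylate, copper-catalysed aerobic oxidation of the mandelate and decarboxylation of the α-keto acid on acidification (the industrial vanillin sequence).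

Step 3
Reactants: 6 vanillin; 7 (E)-1-bromo-2-methylbut-2-ene (tiglyl bromide)
Product: 10 (1R,2R)-1-(4-hydroxy-3-methoxyphenyl)-2,3-dimethylbut-3-en-1-ol, via silylated aldehyde 8 (not isolated), via bis-silyl ether 9 (not isolated)
Conditions: Me3SiCl (2.5 equiv), i-Pr2NEt (1.2 equiv), THF, 0 °C; then 7, CrCl2 (10 mol%), (R,R)-1,8-bis(4-isopropyl-4,5-dihydrooxazol-2-yl)-3,6-diphenyl-9H-carbazole (11 mol%; the ligand enantiomer that gives the 1R,2R alcohol), Mn powder (2 equiv), rt; then 1 M HCl, THF; chromatography to remove any syn isomer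
Reagents that add atoms: none
Why: Catalytic asymmetric Nozaki–Hiyama–Kishi allylation, in which the tiglylchromium species adds through its γ-carbon in a chair transition state (anti, whatever the bromide geometry) while the chiral ligand selects the aldehyde face, so C8' is set as R (the C7' carbinol set with it is erased in step 8).

Step 4
Reactants: 11 resorcinol
Product: 12 1,3-dimethoxybenzene
Conditions: MeI (2.4 equiv), K2CO3 (2.4 equiv), acetone, reflux
Reagents that add atoms: iodomethane, CI
Why: Double Williamson O-methylation.

Step 5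
Reactants: 12 1,3-dimethoxybenzene
Product: 15 2,6-dimethoxyphenol, via aryllithium 13 (not isolated), via arylboronate 14 (not isolated)
Conditions: n-BuLi, THF, 0 °C to rt; then B(OMe)3, −78 °C to rt; then AcOH, 30% H2O2, 0 °C to rt
Reagents that add atoms: hydrogen peroxide, OO
Why: Directed ortho-lithiation at the position between the two methoxy groups, borylation and oxidative C–B to C–O conversion.

Step 6
Reactants: 15 2,6-dimethoxyphenol
Product: 16 4-bromo-2,6-dimethoxyphenol
Conditions: NBS (1.0 equiv), CH2Cl2, −40 °C to 0 °C
Reagents that add atoms: N-bromosuccinimide, BrN1C(=O)CCC1=O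
Why: Electrophilic aromatic bromination para to the free phenol, whose two ortho positions are blocked by methoxy groups.

Step 7
Reactants: 10 (1R,2R)-1-(4-hydroxy-3-methoxyphenyl)-2,3-dimethylbut-3-en-1-ol; 16 4-bromo-2,6-dimethoxyphenol
Product: 18 (1R,2R,3R)-1-(4-hydroxy-3-methoxyphenyl)-4-(4-hydroxy-3,5-dimethoxyphenyl)-2,3-dimethylbutan-1-ol, via alkylborane 17 (not isolated)
Conditions: 9-BBN (3.5 equiv; the excess is taken up by the two OH groups), THF, 0 °C to rt; then 16, Pd(OAc)2 (5 mol%), SPhos (10 mol%), 3 M aq K3PO4, THF, 50 °C; chromatography to remove the minor C8 epimer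
Reagents that add atoms: none
Why: 9-BBN hydroborates the 1,1-disubstituted alkene at the terminal carbon from the face opposite the bulky carbinol arm in the conformer with the allylic C8'–H in the alkene plane (acyclic 1,2-induction, expected about 6–10:1), which gives the 2,3-anti dimethyl pattern (8R), and the primary B-alkyl-9-BBN then undergoes B-alkyl Suzuki–Miyaura coupling with the aryl bromide.

Step 8
Reactants: 18 (1R,2R,3R)-1-(4-hydroxy-3-methoxyphenyl)-4-(4-hydroxy-3,5-dimethoxyphenyl)-2,3-dimethylbutan-1-ol
Product: 21 (−)-(7'R,8R,8'R)-4,4'-dihydroxy-3,3',5-trimethoxy-2,7'-cyclolignan, via quinone methide 19 (not isolated), via spirodienone 20 (not isolated)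
Conditions: K2CO3 (3 equiv), degassed H2O–1,4-dioxane (1:1), 0.01 M, 80 °C, argon; then solvent exchange, CF3CO2H–CH2Cl2 (1:4), 0 °C to rt
Reagents that add atoms: none
Why: Proposed new method: in hot aqueous base the guaiacyl phenolate expels hydroxide to give p-quinone methide 19, and the syringyl phenolate, whose only nucleophilic carbon is the alkyl-bearing para carbon C1 (both ortho carbons carry OMe and C2 is meta to the oxide), closes the five-membered ring by intramolecular 1,6-addition to give spirodienone 20 with the aryl group trans to the C8' methyl; acid then protonates the dienone and the bis-benzylic-type carbon C7' (a far better migrating group than the primary C7) shifts 1,2 from C1 to C2 with retention, or by ionisation and re-closure at C2, which expands the cyclopentane to ring B, restores the phenol and leaves C7' as R, trans to the C8' methyl; the closest known reaction types are the para-alkylative spirocyclisation of phenolates with tethered electrophiles, base-mediated 1,6-additions to p-quinone methides made in the flask from p-hydroxybenzyl alcohols, and the acid-catalysed dienone–phenol rearrangement of spiro[4.5]decadienones to tetralinols, which have not been combined on a dibenzylbutane lignan precursor.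

**Compound list**

1 | catechol (benzene-1,2-diol) | Oc1ccccc1O | starting material
2 | guaiacol (2-methoxyphenol) | COc1ccccc1O | intermediate
3 | glyoxylic acid | O=CC(=O)O | starting material
4 | 4-hydroxy-3-methoxymandelic acid (racemic) | COc1cc(C(O)C(=O)O)ccc1O | intermediate (not isolated)
5 | (4-hydroxy-3-methoxyphenyl)glyoxylic acid | COc1cc(C(=O)C(=O)O)ccc1O | intermediate (not isolated)
6 | vanillin (4-hydroxy-3-methoxybenzaldehyde) | COc1cc(C=O)ccc1O | intermediate
7 | (E)-1-bromo-2-methylbut-2-ene (tiglyl bromide) | C/C=C(\C)CBr | starting material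
8 | 3-methoxy-4-(trimethylsilyloxy)benzaldehyde | COc1cc(C=O)ccc1O[Si](C)(C)C | intermediate (not isolated)
9 | (1R,2R)-1-[3-methoxy-4-(trimethylsilyloxy)phenyl]-2,3-dimethyl-1-(trimethylsilyloxy)but-3-ene | COc1cc(ccc1O[Si](C)(C)C)[C@H](O[Si](C)(C)C)[C@H](C)C(C)=C | intermediate (not isolated)
10 | (1R,2R)-1-(4-hydroxy-3-methoxyphenyl)-2,3-dimethylbut-3-en-1-ol (anti) | COc1cc(ccc1O)[C@H](O)[C@H](C)C(C)=C | intermediate
11 | resorcinol (benzene-1,3-diol) | Oc1cccc(O)c1 | starting material
12 | 1,3-dimethoxybenzene | COc1cccc(OC)c1 | intermediate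
13 | 2,6-dimethoxyphenyllithium | [Li]c1c(OC)cccc1OC | intermediate (not isolated)
14 | dimethyl (2,6-dimethoxyphenyl)boronate | COB(OC)c1c(OC)cccc1OC | intermediate (not isolated)
15 | 2,6-dimethoxyphenol | COc1cccc(OC)c1O | intermediate
16 | 4-bromo-2,6-dimethoxyphenol | COc1cc(Br)cc(OC)c1O | intermediate
17 | 9-[(2R,3R,4R)-4-hydroxy-4-(4-hydroxy-3-methoxyphenyl)-2,3-dimethylbutyl]-9-borabicyclo[3.3.1]nonane (OH groups drawn free; O-borylated in the flask) | COc1cc(ccc1O)[C@H](O)[C@H](C)[C@H](C)CB1C2CCCC1CCC2 | intermediate (not isolated)
18 | (1R,2R,3R)-1-(4-hydroxy-3-methoxyphenyl)-4-(4-hydroxy-3,5-dimethoxyphenyl)-2,3-dimethylbutan-1-ol | COc1cc(ccc1O)[C@H](O)[C@H](C)[C@H](C)Cc1cc(OC)c(O)c(OC)c1 | intermediate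
19 | 4-[(2R,3R)-4-(4-hydroxy-3,5-dimethoxyphenyl)-2,3-dimethylbutylidene]-2-methoxycyclohexa-2,5-dien-1-one (p-quinone methide, alkene geometry not defined) | COC1=CC(=C[C@H](C)[C@H](C)Cc2cc(OC)c(O)c(OC)c2)C=CC1=O | intermediate (not isolated)
20 | (1R,2R,3R)-1-(4-hydroxy-3-methoxyphenyl)-7,9-dimethoxy-2,3-dimethylspiro[4.5]deca-6,9-dien-8-one | COc1cc(ccc1O)[C@H]1[C@H](C)[C@H](C)CC12C=C(OC)C(=O)C(OC)=C2 | intermediate (not isolated)
21 | (−)-(7'R,8R,8'R)-4,4'-dihydroxy-3,3',5-trimethoxy-2,7'-cyclolignan, that is (6R,7R,8R)-8-(4-hydroxy-3-methoxyphenyl)-1,3-dimethoxy-6,7-dimethyl-5,6,7,8-tetrahydronaphthalen-2-ol (aryl trans to the 7-methyl, the two methyls cis) | COc1cc([C@@H]2c3c(cc(OC)c(O)c3OC)C[C@@H](C)[C@H]2C)ccc1O | target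

**Step count and risks**

Total step count: 8. Longest linear sequence: 5 (steps 1, 2, 3, 7, 8 from catechol, or steps 4, 5, 6, 7, 8 from resorcinol).

Steps most likely to fail:

Step 3. Tiglyl bromide is an untested partner for this chromium/bis(oxazolinyl)carbazole system, and any syn isomer or low enantioselectivity puts the wrong C8' into everything that follows. The fallback sets out from 6 and 7 and gives up asymmetric catalysis for racemic synthesis plus resolution: ligand-free addition with stoichiometric CrCl2 in THF (anti-selective) gives the racemic alcohol rac-(1R*,2R*)-1-(4-hydroxy-3-methoxyphenyl)-2,3-dimethylbut-3-en-1-ol F1. This is resolved by preparative chiral SFC (or lipase-mediated acylation), and the 1R,2R enantiomer comes back to the route at 10.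

Step 7. The hydroboration relies on acyclic 1,2-induction for C8, and the electron-rich bromophenol is a slow partner in the coupling. The fallback sets out from 10 and 16 and moves the C8 centre to a catalyst-controlled step. Mizoroki–Heck coupling (Pd(OAc)2, P(o-tol)3, Et3N, DMF, 90 °C) gives the styrene (1R,2R,3E)-1-(4-hydroxy-3-methoxyphenyl)-4-(4-hydroxy-3,5-dimethoxyphenyl)-2,3-dimethylbut-3-en-1-ol F2. Asymmetric hydrogenation of this (E)-1-aryl-2-methylalkene then sets C8 and comes back to the route at 18; the catalyst is [Ir(cod)(L)][B(C6H3(CF3)2)4] with L = 4-tert-butyl-2-[2-(diphenylphosphino)phenyl]-4,5-dihydrooxazole (enantiomer chosen by screening), under H2 (50 bar) in CH2Cl2.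

Step 8 (the proposed new step). The quinone methide 19 may tautomerise to the 4-alkenylphenol under base, which destroys C8', before the five-ring closure, or the spirodienone may not form cleanly. The fallback uses known chemistry and sets out from 18: direct acid-mediated intramolecular Friedel–Crafts alkylation (BF3·OEt2 or CF3CO2H, CH2Cl2, −20 °C to 0 °C), as established for 7'-hydroxy-dibenzylbutanes. The benzylic cation is attacked directly by C2 of ring A, with the aryl group going trans to the C8' methyl. It comes back to the route at 21 and makes no new compound (F0).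

**Further compounds**

F1 | step 3 | rac-(1R*,2R*)-1-(4-hydroxy-3-methoxyphenyl)-2,3-dimethylbut-3-en-1-ol | COc1cc(ccc1O)[C@H](O)[C@H](C)C(C)=C.COc1cc(ccc1O)[C@@H](O)[C@@H](C)C(C)=C
F2 | step 7 | (1R,2R,3E)-1-(4-hydroxy-3-methoxyphenyl)-4-(4-hydroxy-3,5-dimethoxyphenyl)-2,3-dimethylbut-3-en-1-ol | COc1cc(ccc1O)[C@H](O)[C@H](C)/C(C)=C/c1cc(OC)c(O)c(OC)c1
F0 | step 8 | none | none
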